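**Plan**
Rings are lettered A (acetoxy ring), B (middle ring) and C (acid ring). Each is numbered from the carbonyl-bearing C1 through the hydroxyl-bearing C2 round to the methyl-bearing C6.
Enabling feature: on all three rings the C1 carbonyl sits between the C6 methyl and the C2 oxygen. Deleting the three C2 oxygens therefore leaves every ester carbonyl with a single ortho C-H bond, C2-H of its own ring.
Retrosynthetic cuts, in order: the two benzyl-oxygen bonds (C4 ether of ring A, ester of ring C); the three C2-O bonds of rings A, B and C in one operation; the ester bond from the ring B carbonyl to O-C4 of ring C; the ester bond from the ring A carbonyl to O-C4 of ring B; the bond from C1 of ring A to its carbonyl carbon, back to 3-methylcatechol.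
Forward: no ring is built, since all three arenes are purchased. The ring A acid is made in four steps and esterified with ring B as its 4-hydroxy aldehyde, the aldehyde is oxidised, and the acid is esterified with the ring C benzyl ester (growth A to B to C). Threefold C-H oxygenation and one hydrogenolysis finish the route.
Stereochemistry: the target has no stereocentre or other stereo-element, so only site selectivity must be controlled.

Key step: step 9

Remark: positions written C1 to C6 follow the ring numbering of the plan, whereas compound names use IUPAC locants. The four purchased building blocks are taken as commercial. The alpha-chloro ether formed in step 3 is a transient racemate and everything else is achiral, so no SMILES carries a stereodescriptor.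

**Step 1**
Reactants: 1 3-methylcatechol; 2 benzyl bromide
Product: 3 2-(benzyloxy)-6-methylphenol
Conditions: BnBr (1.0 equiv), K2CO3 (1.0 equiv), acetone, reflux, N2
Reagents that add atoms: benzyl bromide 2, BrCc1ccccc1
Why: Williamson ether synthesis with one equivalent of base, in which the oxygen remote from the methyl group is both the more acidic and the less hindered and should be benzylated first, any dibenzyl ether or regioisomer being removed by chromatography.

**Step 2**
Reactants: 3 2-(benzyloxy)-6-methylphenol
Product: 4 2-(benzyloxy)-6-methylphenyl acetate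
Conditions: Ac2O, pyridine, DMAP (cat.), CH2Cl2, rt
Reagents that add atoms: acetic anhydride, CC(=O)OC(C)=O
Why: DMAP-catalysed O-acetylation of the remaining hindered phenol, which installs the acetate of the target and weakens this oxygen as a donor so that the benzyl ether alone steers the next substitution.

**Step 3**
Reactants: 4 2-(benzyloxy)-6-methylphenyl acetate
Product: 6 3-acetoxy-4-(benzyloxy)-2-methylbenzaldehyde, via chloro(methoxy)methyl arene 5 (not isolated)
Conditions: Cl2CHOMe, AgOSO2CF3, CH2Cl2, -78 °C; then H2O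
Reagents that add atoms: dichloromethyl methyl ether, COC(Cl)Cl (formyl carbon); water, O (formyl oxygen)
Why: Rieche formylation in its silver-salt-promoted low-temperature form, in which the alkoxycarbenium ion should attack para to the benzyloxy group (the usual site in 1-alkoxy-2-acyloxyarenes, reinforced here by the ortho methyl) at a temperature where benzyl ether and acetate persist, water then converting 5 into the aldehyde.

**Step 4**
Reactants: 6 3-acetoxy-4-(benzyloxy)-2-methylbenzaldehyde
Product: 7 3-acetoxy-4-(benzyloxy)-2-methylbenzoic acid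
Conditions: NaClO2, NaH2PO4, 2-methyl-2-butene, t-BuOH/THF/H2O, rt
Reagents that add atoms: sodium chlorite, [Na+].[O-]Cl=O
Why: Pinnick oxidation in a weakly acidic buffer converts the aldehyde into the acid without touching acetate or benzyl ether, the alkene trapping the hypochlorous acid that could chlorinate the ring.

**Step 5**
Reactants: 7 3-acetoxy-4-(benzyloxy)-2-methylbenzoic acid; 8 4-hydroxy-2-methylbenzaldehyde
Product: 9 4-formyl-3-methylphenyl 3-acetoxy-4-(benzyloxy)-2-methylbenzoate
Conditions: DCC, DMAP (cat.), CH2Cl2, 0 °C to rt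
Reagents that add atoms: none
Why: Steglich esterification of an acid with a single ortho substituent by a partner that offers a single phenol, the aldehyde of 8 serving as the latent ring B acid so that ring B needs no protecting group.

**Step 6**
Reactants: 9 4-formyl-3-methylphenyl 3-acetoxy-4-(benzyloxy)-2-methylbenzoate
Product: 10 4-{[3-acetoxy-4-(benzyloxy)-2-methylbenzoyl]oxy}-2-methylbenzoic acid
Conditions: NaClO2, NaH2PO4, 2-methyl-2-butene, t-BuOH/THF/H2O, rt
Reagents that add atoms: sodium chlorite, [Na+].[O-]Cl=O
Why: a second Pinnick oxidation, whose buffered medium is too mild to hydrolyse the aryl ester or the acetate, unmasks the ring B acid.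

**Step 7**
Reactants: 11 4-hydroxy-2-methylbenzoic acid; 2 benzyl bromide
Product: 12 benzyl 4-hydroxy-2-methylbenzoate
Conditions: BnBr, KHCO3, DMF, rt to 40 °C
Reagents that add atoms: benzyl bromide 2, BrCc1ccccc1
Why: SN2 alkylation of the carboxylate, since hydrogen carbonate deprotonates only the acid and the phenol stays free for the next coupling.

**Step 8**
Reactants: 10 4-{[3-acetoxy-4-(benzyloxy)-2-methylbenzoyl]oxy}-2-methylbenzoic acid; 12 benzyl 4-hydroxy-2-methylbenzoate
Product: 13 benzyl 4-({4-[(3-acetoxy-4-(benzyloxy)-2-methylbenzoyl)oxy]-2-methylbenzoyl}oxy)-2-methylbenzoate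
Conditions: DCC, DMAP (cat.), CH2Cl2, 0 °C to rt
Reagents that add atoms: none
Why: Steglich esterification, again of a mono-ortho-substituted acid with the only phenol present, run cold with little DMAP so that acyl exchange at the existing aryl esters stays slow.

**Step 9**
Reactants: 13 benzyl 4-({4-[(3-acetoxy-4-(benzyloxy)-2-methylbenzoyl)oxy]-2-methylbenzoyl}oxy)-2-methylbenzoate
Product: 16 benzyl 4-({4-[(3-acetoxy-4-(benzyloxy)-6-hydroxy-2-methylbenzoyl)oxy]-2-hydroxy-6-methylbenzoyl}oxy)-2-hydroxy-6-methylbenzoate, via tris(pinacol boronate) 14 (not isolated), via tris(aryl borate) 15 (not isolated)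
Conditions: B2pin2 (4.5 equiv), [Ir(OMe)(cod)]2 (7.5 mol %), P[3,5-(CF3)2C6H3]3 (30 mol %), octane/mesitylene, 80 °C; volatiles removed, then Me3NO (excess), THF, rt to 50 °C, same flask; pH 6 phosphate buffer work-up
Reagents that add atoms: bis(pinacolato)diboron, CC1(C)OB(OC1(C)C)B1OC(C)(C)C(C)(C)O1 (boron groups of 14 and 15 only); trimethylamine N-oxide, C[N+](C)(C)[O-] (the three C2 oxygens)
Why: Proposed new method: the electron-poor phosphine should give a Lewis-acidic iridium tris(boryl) species (trivalent iridium) with a free site that binds an ester carbonyl oxygen, cleaves the neighbouring C2-H bond through a five-membered iridacycle and releases the C2-Bpin bond, after which Me3NO adds to each boron, the aryl group shifts from boron to oxygen with loss of Me3N, and the buffered work-up hydrolyses the three borates of 15. The closest known reaction type is ortho borylation of single alkyl benzoates with this same catalyst followed by boronate oxidation; ring C of 13 is such an alkyl benzoate, whereas aryl benzoate carbonyls (rings A and B) as directing groups and three events on one molecule are untested. No ring closes and no stereocentre forms, so only site selectivity matters: each carbonyl must deliver boron to C2 of its own acyl ring. The C6 methyl blocks the second ortho site and its sp3 C-H bonds would need a six-membered metallacycle, the aryloxy side would likewise need a six-membered metallacycle on a ring twisted out of the ester plane, C3-H and C5-H are each flanked by a substituent (C3 is shut completely once C2 carries Bpin), and the acetate carbonyl finds no ortho C-H because C4 and C6 of ring A are substituted. The only unhindered C-H bonds lie on the two benzyl groups, which a phosphine-ligated catalyst that is sluggish in undirected borylation should spare, and any oxygen placed there would leave with the benzyl groups in step 10. Until work-up the new oxygens stay masked as borates and the only base present is Me3N, so the acetate and both depside esters should survive.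

**Step 10**
Reactants: 16 benzyl 4-({4-[(3-acetoxy-4-(benzyloxy)-6-hydroxy-2-methylbenzoyl)oxy]-2-hydroxy-6-methylbenzoyl}oxy)-2-hydroxy-6-methylbenzoate
Product: 17 4-({4-[(3-acetoxy-4,6-dihydroxy-2-methylbenzoyl)oxy]-2-hydroxy-6-methylbenzoyl}oxy)-2-hydroxy-6-methylbenzoic acid
Conditions: H2 (1 atm), 10% Pd/C, EtOAc/THF, rt
Reagents that add atoms: none
Why: catalytic hydrogenolysis of the benzyl aryl ether and the benzyl ester under neutral aprotic conditions, which leave aryl esters and the acetate intact and supply no base that could move the acetyl group from the C5 to the C4 oxygen of ring A.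

**Compound list**
1 | 3-methylcatechol | Cc1cccc(O)c1O | starting material
2 | benzyl bromide | BrCc1ccccc1 | starting material
3 | 2-(benzyloxy)-6-methylphenol | Cc1cccc(OCc2ccccc2)c1O | intermediate
4 | 2-(benzyloxy)-6-methylphenyl acetate | CC(=O)Oc1c(C)cccc1OCc1ccccc1 | intermediate
5 | 6-(benzyloxy)-3-[chloro(methoxy)methyl]-2-methylphenyl acetate (racemic, not isolated) | COC(Cl)c1ccc(OCc2ccccc2)c(OC(C)=O)c1C | intermediate
6 | 3-acetoxy-4-(benzyloxy)-2-methylbenzaldehyde | CC(=O)Oc1c(OCc2ccccc2)ccc(C=O)c1C | intermediate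
7 | 3-acetoxy-4-(benzyloxy)-2-methylbenzoic acid | CC(=O)Oc1c(OCc2ccccc2)ccc(C(=O)O)c1C | intermediate
8 | 4-hydroxy-2-methylbenzaldehyde | Cc1cc(O)ccc1C=O | starting material
9 | 4-formyl-3-methylphenyl 3-acetoxy-4-(benzyloxy)-2-methylbenzoate | CC(=O)Oc1c(OCc2ccccc2)ccc(C(=O)Oc2ccc(C=O)c(C)c2)c1C | intermediate
10 | 4-{[3-acetoxy-4-(benzyloxy)-2-methylbenzoyl]oxy}-2-methylbenzoic acid | CC(=O)Oc1c(OCc2ccccc2)ccc(C(=O)Oc2ccc(C(=O)O)c(C)c2)c1C | intermediate
11 | 4-hydroxy-2-methylbenzoic acid | Cc1cc(O)ccc1C(=O)O | starting material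
12 | benzyl 4-hydroxy-2-methylbenzoate | Cc1cc(O)ccc1C(=O)OCc1ccccc1 | intermediate
13 | benzyl 4-({4-[(3-acetoxy-4-(benzyloxy)-2-methylbenzoyl)oxy]-2-methylbenzoyl}oxy)-2-methylbenzoate (tris(2-deoxy) tridepside) | CC(=O)Oc1c(OCc2ccccc2)ccc(C(=O)Oc2ccc(C(=O)Oc3ccc(C(=O)OCc4ccccc4)c(C)c3)c(C)c2)c1C | intermediate
14 | 13 carrying a 4,4,5,5-tetramethyl-1,3,2-dioxaborolan-2-yl group in place of H at C2 of rings A, B and C (not isolated) | CC(=O)Oc1c(OCc2ccccc2)cc(B2OC(C)(C)C(C)(C)O2)c(C(=O)Oc2cc(C)c(C(=O)Oc3cc(C)c(C(=O)OCc4ccccc4)c(B4OC(C)(C)C(C)(C)O4)c3)c(B3OC(C)(C)C(C)(C)O3)c2)c1C | intermediate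
15 | 13 carrying a (4,4,5,5-tetramethyl-1,3,2-dioxaborolan-2-yl)oxy group at C2 of rings A, B and C (not isolated) | CC(=O)Oc1c(OCc2ccccc2)cc(OB2OC(C)(C)C(C)(C)O2)c(C(=O)Oc2cc(C)c(C(=O)Oc3cc(C)c(C(=O)OCc4ccccc4)c(OB4OC(C)(C)C(C)(C)O4)c3)c(OB3OC(C)(C)C(C)(C)O3)c2)c1C | intermediate
16 | benzyl 4-({4-[(3-acetoxy-4-(benzyloxy)-6-hydroxy-2-methylbenzoyl)oxy]-2-hydroxy-6-methylbenzoyl}oxy)-2-hydroxy-6-methylbenzoate | CC(=O)Oc1c(OCc2ccccc2)cc(O)c(C(=O)Oc2cc(C)c(C(=O)Oc3cc(C)c(C(=O)OCc4ccccc4)c(O)c3)c(O)c2)c1C | intermediate
17 | 4-({4-[(3-acetoxy-4,6-dihydroxy-2-methylbenzoyl)oxy]-2-hydroxy-6-methylbenzoyl}oxy)-2-hydroxy-6-methylbenzoic acid (CNP0154030.0) | CC(=O)Oc1c(O)cc(O)c(C(=O)Oc2cc(C)c(C(=O)Oc3cc(C)c(C(=O)O)c(O)c3)c(O)c2)c1C | target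

**Step count**
Total step count: 10.
Longest linear sequence: 9 (steps 1 to 6, then 8, 9 and 10). Step 7 is the side branch.

**Steps most likely to fail**

*Step 9.* Aryl ester carbonyls are weaker donors than an alkyl ester carbonyl. Binding to iridium may be too weak, and the borylation may stall after ring C. It may also drift to the aryloxy side or to the benzyl rings, or suffer from poor solubility of the substrate in hydrocarbon solvent.

The fallback uses known chemistry, sets out from 7 and comes back at 16. It moves the C-H oxygenation to one ring, where the substrate is an ordinary single alkyl benzoate, and buys in the other two C2 oxygens.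
- Acid 7 is treated with tert-butyl 2,2,2-trichloroacetimidate in CH2Cl2/cyclohexane to give tert-butyl 3-acetoxy-4-(benzyloxy)-2-methylbenzoate F1.
- Ortho borylation with B2pin2, [Ir(OMe)(cod)]2 and P[3,5-(CF3)2C6H3]3 in octane at 80 °C gives tert-butyl 3-acetoxy-4-(benzyloxy)-2-methyl-6-(4,4,5,5-tetramethyl-1,3,2-dioxaborolan-2-yl)benzoate F2.
- Me3NO converts this into the aryl borate tert-butyl 3-acetoxy-4-(benzyloxy)-2-methyl-6-[(4,4,5,5-tetramethyl-1,3,2-dioxaborolan-2-yl)oxy]benzoate F3.
- Aqueous work-up gives tert-butyl 3-acetoxy-4-(benzyloxy)-6-hydroxy-2-methylbenzoate F4, and CF3CO2H in CH2Cl2 at 0 °C frees 3-acetoxy-4-(benzyloxy)-6-hydroxy-2-methylbenzoic acid F5.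
- Classical depside condensation (DCC, toluene) leaves hydroxyls hydrogen-bonded to an ortho carbonyl unacylated. It joins F5 to the 4-hydroxyl of commercial 2,4-dihydroxy-6-methylbenzaldehyde (Cc1cc(O)cc(O)c1C=O) to give 4-formyl-3-hydroxy-5-methylphenyl 3-acetoxy-4-(benzyloxy)-6-hydroxy-2-methylbenzoate F6.
- Chlorite oxidation (NaClO2, sulfamic acid) gives 4-{[3-acetoxy-4-(benzyloxy)-6-hydroxy-2-methylbenzoyl]oxy}-2-hydroxy-6-methylbenzoic acid F7.
- Commercial orsellinic acid (Cc1cc(O)cc(O)c1C(=O)O) with 2 and KHCO3 in DMF gives benzyl 2,4-dihydroxy-6-methylbenzoate F8.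
- A second DCC condensation of F7 with the 4-hydroxyl of F8 gives 16.

*Step 3.* Acid released during the formylation may strip the benzyl ether, or the electrophile may attack ortho instead of para to the ether.

The fallback sets out from 4 and comes back at 6. It replaces the Lewis-acid electrophile with a halogenation and carbonylation pair.
- NBS in MeCN, a strongly para-selective bromination of aryl ethers, gives 6-(benzyloxy)-3-bromo-2-methylphenyl acetate F9.
- Reductive carbonylation of F9 with Pd(OAc)2, P(1-adamantyl)2(n-Bu), TMEDA and CO/H2 in toluene at 100 °C gives 6. These conditions contain no nucleophile that could remove the acetate.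

*Step 1.* Discrimination between the two catechol oxygens may be poor, and double alkylation may compete.

The fallback sets out from 1 and comes back at 6. It differentiates the oxygens by acidity after the aldehyde is in place.
- Compound 1 is dimethylated (MeI, K2CO3, acetone) to 1,2-dimethoxy-3-methylbenzene F10.
- Vilsmeier-Haack formylation (POCl3, DMF) occurs para to the unhindered, conjugated methoxy group and gives 3,4-dimethoxy-2-methylbenzaldehyde F11.
- BBr3 in CH2Cl2 gives 3,4-dihydroxy-2-methylbenzaldehyde F12.
- The 4-hydroxyl of F12 lies para to the aldehyde and is clearly the more acidic, while the 3-hydroxyl is crowded by the methyl group. Treatment with 2, NaHCO3 and NaI in DMF therefore gives 4-(benzyloxy)-3-hydroxy-2-methylbenzaldehyde F13.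
- Acetylation (Ac2O, pyridine) then gives 6.

**Further compounds**
F1 | step 9 | tert-butyl 3-acetoxy-4-(benzyloxy)-2-methylbenzoate | CC(=O)Oc1c(OCc2ccccc2)ccc(C(=O)OC(C)(C)C)c1C
F2 | step 9 | tert-butyl 3-acetoxy-4-(benzyloxy)-2-methyl-6-(4,4,5,5-tetramethyl-1,3,2-dioxaborolan-2-yl)benzoate | CC(=O)Oc1c(OCc2ccccc2)cc(B2OC(C)(C)C(C)(C)O2)c(C(=O)OC(C)(C)C)c1C
F3 | step 9 | tert-butyl 3-acetoxy-4-(benzyloxy)-2-methyl-6-[(4,4,5,5-tetramethyl-1,3,2-dioxaborolan-2-yl)oxy]benzoate | CC(=O)Oc1c(OCc2ccccc2)cc(OB2OC(C)(C)C(C)(C)O2)c(C(=O)OC(C)(C)C)c1C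
F4 | step 9 | tert-butyl 3-acetoxy-4-(benzyloxy)-6-hydroxy-2-methylbenzoate | CC(=O)Oc1c(OCc2ccccc2)cc(O)c(C(=O)OC(C)(C)C)c1C
F5 | step 9 | 3-acetoxy-4-(benzyloxy)-6-hydroxy-2-methylbenzoic acid | CC(=O)Oc1c(OCc2ccccc2)cc(O)c(C(=O)O)c1C
F6 | step 9 | 4-formyl-3-hydroxy-5-methylphenyl 3-acetoxy-4-(benzyloxy)-6-hydroxy-2-methylbenzoate | CC(=O)Oc1c(OCc2ccccc2)cc(O)c(C(=O)Oc2cc(C)c(C=O)c(O)c2)c1C
F7 | step 9 | 4-{[3-acetoxy-4-(benzyloxy)-6-hydroxy-2-methylbenzoyl]oxy}-2-hydroxy-6-methylbenzoic acid | CC(=O)Oc1c(OCc2ccccc2)cc(O)c(C(=O)Oc2cc(C)c(C(=O)O)c(O)c2)c1C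
F8 | step 9 | benzyl 2,4-dihydroxy-6-methylbenzoate | Cc1cc(O)cc(O)c1C(=O)OCc1ccccc1
F9 | step 3 | 6-(benzyloxy)-3-bromo-2-methylphenyl acetate | CC(=O)Oc1c(OCc2ccccc2)ccc(Br)c1C
F10 | step 1 | 1,2-dimethoxy-3-methylbenzene | COc1cccc(C)c1OC
F11 | step 1 | 3,4-dimethoxy-2-methylbenzaldehyde | COc1ccc(C=O)c(C)c1OC
F12 | step 1 | 3,4-dihydroxy-2-methylbenzaldehyde | Cc1c(C=O)ccc(O)c1O
F13 | step 1 | 4-(benzyloxy)-3-hydroxy-2-methylbenzaldehyde | Cc1c(C=O)ccc(OCc2ccccc2)c1O
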